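**Retrosynthetic overview**

- Numbering: ring C1 (angelate carbinol), C2, C3=C4 (Me on C4), C5, C6, C7 (isopropyl; C11 is its CH, C12 one of its methyls), C8 (OAc), C9 and C10 (oxirane, Me on C10). The strategy rests on the C8 oxygen next to the three-carbon branch at C7 in the ten-membered ring, the homoallylic alcohol pattern left by a [2,3]-Wittig shift.
- C7–C8 is cut back to a 13-membered bis-allylic ether (C8–O–C12). Lithiation at C8 contracts it to the ten-membered carbocycle, and the ether oxygen becomes the C8 oxygen.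
- The ether comes from Williamson closure (O–C12) of a seco chloro alcohol. C1–C2 is made by α-selective allylbarium acylation of a Weinreb amide from 3-methylfuran-2(5H)-one, followed by CBS reduction (C1). The Z C7=C11 olefin comes from a Still–Gennari olefination on the aldehyde obtained from geranyl acetate.
- After contraction: hydrogenation of the isopropenyl group, C8–OH-directed epoxidation of C9=C10, acetylation, desilylation, angeloylation.
- Ring order: 13-membered oxacycle (step 16), ten-membered carbocycle (step 17), oxirane (step 19).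

Key step: step 17

Remark: the C7=C11 olefin of the 13-membered ether is built as Z (not the E geometry that allylic oxidation of a geranyl unit gives), because through the exo envelope only a Z olefin leads to the C7/C8 pattern of the target (isopropyl and oxygen on opposite sides of the backbone C6–C7–C8–C9); the E olefin would give the C7 epimer.

**Route**

Step 1
Reactants: 1 geranyl acetate
Product: 2 (2E)-5-(3,3-dimethyloxiran-2-yl)-3-methylpent-2-en-1-yl acetate (racemic)
Conditions: mCPBA (1.05 equiv), NaHCO3, CH2Cl2, 0 °C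
Reagents that add atoms: 3-chloroperoxybenzoic acid, OOC(=O)c1cccc(Cl)c1
Why: Prilezhaev epoxidation with one equivalent of peracid takes the electron-richer remote trisubstituted olefin and leaves the one deactivated by the allylic acetate; the racemic epoxide stereocentre is destroyed in step 2.

Step 2
Reactants: 2 epoxide
Product: 4 (2E)-3-methyl-6-oxohex-2-en-1-yl acetate, via glycol 3 (not isolated)
Conditions: H5IO6, THF/H2O, 0 °C
Reagents that add atoms: none
Why: Acid opens the epoxide to the glycol, with water entering at the tertiary carbon so that the aldehyde keeps the former epoxide oxygen, and periodate (Malaprade) cleavage then gives the aldehyde without touching the allylic acetate or the E olefin.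

Step 3
Reactants: 4 aldehyde; 5 ethyl 2-[bis(2,2,2-trifluoroethoxy)phosphoryl]propanoate
Product: 6 ethyl (2Z,6E)-8-acetoxy-2,6-dimethylocta-2,6-dienoate
Conditions: 5, KN(SiMe3)2, 18-crown-6, THF, −78 °C; then 4
Reagents that add atoms: none
Why: Still–Gennari olefination: the trifluoroethyl phosphonate adduct collapses faster than it equilibrates, so the trisubstituted enoate should form with ester and chain cis (Z), the geometry that C7=C11 must carry into the key step.

Step 4
Reactants: 6 acetoxy enoate
Product: 7 ethyl (2Z,6E)-8-hydroxy-2,6-dimethylocta-2,6-dienoate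
Conditions: K2CO3 (0.3 equiv), EtOH, 0 °C to rt
Reagents that add atoms: none
Why: Carbonate-catalysed transesterification removes the acetate, whereas ethanolysis of the conjugated ethyl ester is degenerate and conjugate addition to the α-methyl enoate is slow.

Step 5
Reactants: 7 hydroxy enoate
Product: 9 ethyl (2Z,6E)-8-chloro-2,6-dimethylocta-2,6-dienoate, via allylic mesylate 8 (not isolated)
Conditions: MsCl, 2,4,6-collidine, LiCl, DMF, 0 °C
Reagents that add atoms: lithium chloride, [Li+].[Cl-]
Why: Collington–Meyers chlorination: chloride displaces the primary allylic mesylate by SN2 under buffered conditions, without allylic transposition or loss of the E geometry.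

Step 6
Reactants: 9 chloro enoate
Product: 10 (2Z,6E)-8-chloro-2,6-dimethylocta-2,6-dien-1-ol
Conditions: i-Bu2AlH (2.2 equiv), CH2Cl2, −78 °C; aq. potassium sodium tartrate
Reagents that add atoms: none
Why: i-Bu2AlH reduces the enoate 1,2 to the allylic alcohol at −78 °C, conditions under which the allylic chloride and both olefin geometries are untouched.

Step 7
Reactants: 10 chloro alcohol
Product: 11 [(2Z,6E)-8-chloro-2,6-dimethylocta-2,6-dien-1-yl]oxy(triethyl)silane
Conditions: Et3SiCl, imidazole, CH2Cl2, 0 °C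
Reagents that add atoms: chlorotriethylsilane, CC[Si](CC)(CC)Cl
Why: Imidazole-mediated silylation protects the primary hydroxyl without forming an alkoxide, so the allylic chloride is not displaced; the triethylsilyl group can later be removed beside tert-butyldimethylsilyl ethers.

Step 8
Reactants: 12 3-methylfuran-2(5H)-one
Product: 13 (2Z)-4-hydroxy-N-methoxy-N,2-dimethylbut-2-enamide
Conditions: MeNHOMe·HCl, AlMe3, CH2Cl2, 0 °C to rt
Reagents that add atoms: N,O-dimethylhydroxylamine hydrochloride, CNOC.Cl
Why: Weinreb aminolysis of the lactone by the aluminium amide formed from AlMe3 and the amine salt; the ring fixes hydroxymethyl and carbonyl cis, which is the Z geometry of C9=C10.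

Step 9
Reactants: 13 hydroxy amide
Product: 14 (2Z)-4-[(tert-butyldimethylsilyl)oxy]-N-methoxy-N,2-dimethylbut-2-enamide
Conditions: t-BuMe2SiCl, imidazole, CH2Cl2, 0 °C
Reagents that add atoms: tert-butyldimethylsilyl chloride, CC(C)(C)[Si](C)(C)Cl
Why: Immediate silylation under mild imidazole conditions blocks relactonisation of the (Z)-γ-hydroxy amide and masks the C8 oxygen.

Step 10
Reactants: 11 allylic chloride; 14 Weinreb amide
Product: 16 (2Z,6E,10Z)-1-[(tert-butyldimethylsilyl)oxy]-3,7,11-trimethyl-12-[(triethylsilyl)oxy]dodeca-2,6,10-trien-4-one (chain atoms 1–12 of this name are C8, C9, C10, C1, C2, C3, C4, C5, C6, C7, C11, C12 of the ring numbering), via allylbarium chloride 15 (not isolated)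
Conditions: BaI2, lithium biphenylide (2 equiv), THF, rt; then 11, −78 °C; then 14, −78 °C; pH 7 buffer
Reagents that add atoms: none
Why: Activated zerovalent barium inserts into the allylic chloride at −78 °C to give an allylbarium that keeps its E geometry and reacts at its α-carbon, and its addition to the N-methoxy-N-methylamide stops at the chelated tetrahedral adduct (Weinreb ketone synthesis), so the β,γ-unsaturated (Z)-enone is released only on buffered work-up.

Step 11
Reactants: 16 ketone
Product: 17 (2Z,4S,6E,10Z)-1-[(tert-butyldimethylsilyl)oxy]-3,7,11-trimethyl-12-[(triethylsilyl)oxy]dodeca-2,6,10-trien-4-ol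
Conditions: (R)-2-methyl-CBS-oxazaborolidine (0.5 equiv), catecholborane, toluene, −78 °C
Reagents that add atoms: none
Why: Corey–Bakshi–Shibata reduction: the ketone binds to the catalyst boron anti to the bulkier α-branched alkenyl group and hydride is delivered to the face that gives the (S)-carbinol at C1, while catecholborane at −78 °C avoids hydroboration and 1,4-reduction.

Step 12
Reactants: 17 allylic alcohol
Product: 18 (2Z,4S,6E,10Z)-1,4-bis[(tert-butyldimethylsilyl)oxy]-3,7,11-trimethyl-12-[(triethylsilyl)oxy]dodeca-2,6,10-triene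
Conditions: t-BuMe2SiCl, imidazole, DMF, rt
Reagents that add atoms: tert-butyldimethylsilyl chloride, CC(C)(C)[Si](C)(C)Cl
Why: Standard silylation of the secondary allylic alcohol; the C1 silyl ether keeps this oxygen out of the etherification and later biases the ring contraction.

Step 13
Reactants: 18 tris-silyl ether
Product: 19 (2Z,6E,9S,10Z)-9,12-bis[(tert-butyldimethylsilyl)oxy]-2,6,10-trimethyldodeca-2,6,10-trien-1-ol (C12 hydroxyl free)
Conditions: PPTS (0.1 equiv), MeOH/CH2Cl2, 0 °C
Reagents that add atoms: none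
Why: Mild acid methanolysis cleaves the primary triethylsilyl ether much faster than the primary and secondary tert-butyldimethylsilyl ethers.

Step 14
Reactants: 19 C12 alcohol
Product: 21 (2Z,4S,6E,10Z)-1,4-bis[(tert-butyldimethylsilyl)oxy]-12-chloro-3,7,11-trimethyldodeca-2,6,10-triene, via allylic mesylate 20 (not isolated)
Conditions: MsCl, 2,4,6-collidine, LiCl, DMF, 0 °C
Reagents that add atoms: lithium chloride, [Li+].[Cl-]
Why: Collington–Meyers chlorination as in step 5, SN2 at the primary allylic mesylate with retention of the Z geometry at C7=C11.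

Step 15
Reactants: 21 C12 chloride
Product: 22 (2Z,4S,6E,10Z)-4-[(tert-butyldimethylsilyl)oxy]-12-chloro-3,7,11-trimethyldodeca-2,6,10-trien-1-ol (C8 hydroxyl free)
Conditions: HF·pyridine, pyridine, THF, 0 °C
Reagents that add atoms: none
Why: Buffered HF·pyridine removes the unhindered primary tert-butyldimethylsilyl ether selectively over the secondary one at C1, in a non-nucleophilic medium that leaves the allylic chloride intact.

Step 16
Reactants: 22 seco chloro alcohol
Product: 23 (3Z,5S,7E,11Z)-5-[(tert-butyldimethylsilyl)oxy]-4,8,12-trimethyl-1-oxacyclotrideca-3,7,11-triene (oxacycle atoms O1, C2–C13 are O, C8, C9, C10, C1, C2, C3, C4, C5, C6, C7, C11, C12 of the ring numbering)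
Conditions: NaH, Bu4NI (cat.), THF, 50 °C, syringe-pump addition (2 mM)
Reagents that add atoms: none
Why: Intramolecular Williamson etherification under high dilution: the primary C8 alkoxide displaces the primary allylic chloride at C12 by SN2 to close the 13-membered ring without a new stereocentre, three olefins stiffen the chain, and alkylation of the primary alkoxide should outrun a 1,4 oxygen-to-oxygen silyl shift from C1.

Step 17
Reactants: 23 13-membered bis-allylic ether
Product: 25 (1S,3E,7S,8S,9Z)-1-[(tert-butyldimethylsilyl)oxy]-4,10-dimethyl-7-(prop-1-en-2-yl)cyclodeca-3,9-dien-8-ol (ring numbering of the overview), via C8-lithiated ether 24 (not isolated)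
Conditions: n-BuLi (1.5 equiv), THF, −78 to −25 °C; then H2O
Reagents that add atoms: none
Why: n-BuLi removes a proton from the C8 ether methylene and the α-oxyallyllithium attacks C7 through a five-membered envelope (C8–O–C12–C11=C7) while the O–C12 bond breaks and C11=C12 becomes the isopropenyl olefin, an anionic [2,3]-Wittig rearrangement. The closest known reaction type is the [2,3]-Wittig ring contraction of farnesane-type 13-membered diallylic or allyl propargyl ethers to germacrane carbocycles. The ten-membered carbocycle C1–C10 is closed by ring contraction, a transannular C7–C8 bond formation inside the 13-membered ether with loss of the C12–O bridge, not by end-to-end cyclisation. C7 is set by the olefin geometry: with the C9 vinyl group exo on the envelope, the Z C7=C11 olefin gives C8–OH and the C7–C6 bond syn along the chain C9–C8–C7–C11, which puts isopropenyl and hydroxyl on opposite sides of the ring backbone as in the target. C8 is set by C1: A(1,3) strain across the Z C9=C10 unit keeps C1–H in the olefin plane, so the C2 tether and with it C7 lie on one face of the C8–C9–C10 allyl anion and the silyloxy group on the other, which corresponds to the C1/C8 relationship of the target. The step needs lithiation at C8 and not at C12 (C8 is the O–CH2–CH= position, whereas C12 sits on the methyl-bearing sp2 carbon and its anion could only shift onto the fully substituted C10), and [2,3] shift over [1,2] shift and oxy-Cope rearrangement, which low temperature and the lithium counterion should secure.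

Step 18
Reactants: 25 dienol
Product: 26 (1S,3E,7S,8R,9Z)-1-[(tert-butyldimethylsilyl)oxy]-4,10-dimethyl-7-(propan-2-yl)cyclodeca-3,9-dien-8-ol
Conditions: RhCl(PPh3)3 (cat.), H2 (1 atm), benzene, rt
Reagents that add atoms: none
Why: Homogeneous hydrogenation with RhCl(PPh3)3 reduces the unhindered 1,1-disubstituted isopropenyl olefin much faster than the two trisubstituted ring olefins, and it also removes the 3-hydroxy-1,5-diene that could undergo oxy-Cope rearrangement (the C8 descriptor changes by priority only).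

Step 19
Reactants: 26 allylic alcohol
Product: 27 (1S,3E,7S,8R,9S,10S)-1-[(tert-butyldimethylsilyl)oxy]-9,10-epoxy-4,10-dimethyl-7-(propan-2-yl)cyclodec-3-en-8-ol
Conditions: VO(acac)2 (cat.), t-BuOOH, CH2Cl2, 0 °C
Reagents that add atoms: tert-butyl hydroperoxide, CC(C)(C)OO
Why: Hydroxyl-directed epoxidation: the C8 vanadate delivers oxygen to C9=C10 from the face of the C8 oxygen in the conformer that holds C8–H in the olefin plane to avoid A(1,3) strain with the cis C1 substituent (threo product, setting C9 and C10 as in the target), and the unactivated C3=C4 olefin is not touched.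

Step 20
Reactants: 27 epoxy alcohol
Product: 28 (1S,3E,7S,8R,9S,10S)-1-[(tert-butyldimethylsilyl)oxy]-9,10-epoxy-4,10-dimethyl-7-(propan-2-yl)cyclodec-3-en-8-yl acetate
Conditions: Ac2O, pyridine, DMAP (cat.), CH2Cl2, rt
Reagents that add atoms: acetic anhydride, CC(=O)OC(C)=O
Why: DMAP-catalysed acylation of the hindered secondary C8 hydroxyl, the only acylable group in the molecule.

Step 21
Reactants: 28 silyl ether
Product: 29 (1S,3E,7S,8R,9S,10R)-8-acetoxy-9,10-epoxy-4,10-dimethyl-7-(propan-2-yl)cyclodec-3-en-1-ol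
Conditions: Bu4NF, AcOH, THF, 0 °C to rt
Reagents that add atoms: none
Why: Fluoride cleaves the C1 silyl ether, with acetic acid buffering the alkoxide so that acetate migration and Payne rearrangement of the 2,3-epoxy alcohol are suppressed (the C10 descriptor changes by priority only).

Step 22
Reactants: 29 epoxy alcohol; 30 angelic acid
Product: 32 (1S,3E,7S,8R,9S,10R)-8-acetoxy-9,10-epoxy-4,10-dimethyl-7-(propan-2-yl)cyclodec-3-en-1-yl (2Z)-2-methylbut-2-enoate (CNP0180504.6), via mixed anhydride 31 (not isolated)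
Conditions: 30, 2,4,6-trichlorobenzoyl chloride, Et3N, toluene, rt; then 29, toluene, 80 °C
Reagents that add atoms: none
Why: Yamaguchi-type esterification through the mixed anhydride of angelic acid, run without DMAP because nucleophilic catalysts isomerise angelates to tiglates; the alcohol attacks the less hindered angeloyl carbonyl and the C1 configuration is retained.

**Compound list**

1 | geranyl acetate | CC(C)=CCC/C(C)=C/COC(C)=O | starting material
2 | (2E)-5-(3,3-dimethyloxiran-2-yl)-3-methylpent-2-en-1-yl acetate (racemic) | CC1(C)OC1CC/C(C)=C/COC(C)=O | intermediate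
3 | (2E)-6,7-dihydroxy-3,7-dimethyloct-2-en-1-yl acetate (glycol, not isolated) | CC(C)(O)C(O)CC/C(C)=C/COC(C)=O | intermediate
4 | (2E)-3-methyl-6-oxohex-2-en-1-yl acetate | O=CCC/C(C)=C/COC(C)=O | intermediate
5 | ethyl 2-[bis(2,2,2-trifluoroethoxy)phosphoryl]propanoate | CCOC(=O)C(C)P(=O)(OCC(F)(F)F)OCC(F)(F)F | starting material
6 | ethyl (2Z,6E)-8-acetoxy-2,6-dimethylocta-2,6-dienoate | CCOC(=O)/C(C)=C\CC/C(C)=C/COC(C)=O | intermediate
7 | ethyl (2Z,6E)-8-hydroxy-2,6-dimethylocta-2,6-dienoate | CCOC(=O)/C(C)=C\CC/C(C)=C/CO | intermediate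
8 | ethyl (2Z,6E)-8-(methanesulfonyloxy)-2,6-dimethylocta-2,6-dienoate (not isolated) | CCOC(=O)/C(C)=C\CC/C(C)=C/COS(C)(=O)=O | intermediate
9 | ethyl (2Z,6E)-8-chloro-2,6-dimethylocta-2,6-dienoate | CCOC(=O)/C(C)=C\CC/C(C)=C/CCl | intermediate
10 | (2Z,6E)-8-chloro-2,6-dimethylocta-2,6-dien-1-ol | OC/C(C)=C\CC/C(C)=C/CCl | intermediate
11 | [(2Z,6E)-8-chloro-2,6-dimethylocta-2,6-dien-1-yl]oxy(triethyl)silane | CC[Si](CC)(CC)OC/C(C)=C\CC/C(C)=C/CCl | intermediate
12 | 3-methylfuran-2(5H)-one | CC1=CCOC1=O | starting material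
13 | (2Z)-4-hydroxy-N-methoxy-N,2-dimethylbut-2-enamide | CON(C)C(=O)/C(C)=C\CO | intermediate
14 | (2Z)-4-[(tert-butyldimethylsilyl)oxy]-N-methoxy-N,2-dimethylbut-2-enamide | CON(C)C(=O)/C(C)=C\CO[Si](C)(C)C(C)(C)C | intermediate
15 | [(2E,6Z)-3,7-dimethyl-8-(triethylsilyloxy)octa-2,6-dien-1-yl]barium chloride (not isolated) | Cl[Ba]C/C=C(\C)CC/C=C(/C)CO[Si](CC)(CC)CC | intermediate
16 | (2Z,6E,10Z)-1-[(tert-butyldimethylsilyl)oxy]-3,7,11-trimethyl-12-[(triethylsilyl)oxy]dodeca-2,6,10-trien-4-one | CC(C)(C)[Si](C)(C)OC/C=C(/C)C(=O)C/C=C(\C)CC/C=C(/C)CO[Si](CC)(CC)CC | intermediate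
17 | (2Z,4S,6E,10Z)-1-[(tert-butyldimethylsilyl)oxy]-3,7,11-trimethyl-12-[(triethylsilyl)oxy]dodeca-2,6,10-trien-4-ol | CC(C)(C)[Si](C)(C)OC/C=C(/C)[C@@H](O)C/C=C(\C)CC/C=C(/C)CO[Si](CC)(CC)CC | intermediate
18 | (2Z,4S,6E,10Z)-1,4-bis[(tert-butyldimethylsilyl)oxy]-3,7,11-trimethyl-12-[(triethylsilyl)oxy]dodeca-2,6,10-triene | CC(C)(C)[Si](C)(C)OC/C=C(/C)[C@@H](O[Si](C)(C)C(C)(C)C)C/C=C(\C)CC/C=C(/C)CO[Si](CC)(CC)CC | intermediate
19 | (2Z,6E,9S,10Z)-9,12-bis[(tert-butyldimethylsilyl)oxy]-2,6,10-trimethyldodeca-2,6,10-trien-1-ol | CC(C)(C)[Si](C)(C)OC/C=C(/C)[C@@H](O[Si](C)(C)C(C)(C)C)C/C=C(\C)CC/C=C(/C)CO | intermediate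
20 | methanesulfonate of 19 (not isolated) | CC(C)(C)[Si](C)(C)OC/C=C(/C)[C@@H](O[Si](C)(C)C(C)(C)C)C/C=C(\C)CC/C=C(/C)COS(C)(=O)=O | intermediate
21 | (2Z,4S,6E,10Z)-1,4-bis[(tert-butyldimethylsilyl)oxy]-12-chloro-3,7,11-trimethyldodeca-2,6,10-triene | CC(C)(C)[Si](C)(C)OC/C=C(/C)[C@@H](O[Si](C)(C)C(C)(C)C)C/C=C(\C)CC/C=C(/C)CCl | intermediate
22 | (2Z,4S,6E,10Z)-4-[(tert-butyldimethylsilyl)oxy]-12-chloro-3,7,11-trimethyldodeca-2,6,10-trien-1-ol | OC/C=C(/C)[C@@H](O[Si](C)(C)C(C)(C)C)C/C=C(\C)CC/C=C(/C)CCl | intermediate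
23 | (3Z,5S,7E,11Z)-5-[(tert-butyldimethylsilyl)oxy]-4,8,12-trimethyl-1-oxacyclotrideca-3,7,11-triene | CC(C)(C)[Si](C)(C)O[C@H]1C/C=C(\C)CC/C=C(/C)COC/C=C1/C | intermediate
24 | 2-lithio derivative of 23, lithium on the ether carbon C8 (not isolated) | CC(C)(C)[Si](C)(C)O[C@H]1C/C=C(\C)CC/C=C(/C)COC([Li])/C=C1/C | intermediate
25 | (1S,3E,7S,8S,9Z)-1-[(tert-butyldimethylsilyl)oxy]-4,10-dimethyl-7-(prop-1-en-2-yl)cyclodeca-3,9-dien-8-ol | CC(C)(C)[Si](C)(C)O[C@H]1C/C=C(\C)CC[C@@H](C(C)=C)[C@@H](O)/C=C1/C | intermediate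
26 | (1S,3E,7S,8R,9Z)-1-[(tert-butyldimethylsilyl)oxy]-4,10-dimethyl-7-(propan-2-yl)cyclodeca-3,9-dien-8-ol | CC(C)(C)[Si](C)(C)O[C@H]1C/C=C(\C)CC[C@@H](C(C)C)[C@@H](O)/C=C1/C | intermediate
27 | (1S,3E,7S,8R,9S,10S)-1-[(tert-butyldimethylsilyl)oxy]-9,10-epoxy-4,10-dimethyl-7-(propan-2-yl)cyclodec-3-en-8-ol | CC(C)(C)[Si](C)(C)O[C@H]1C/C=C(\C)CC[C@@H](C(C)C)[C@@H](O)[C@@H]2O[C@]12C | intermediate
28 | (1S,3E,7S,8R,9S,10S)-1-[(tert-butyldimethylsilyl)oxy]-9,10-epoxy-4,10-dimethyl-7-(propan-2-yl)cyclodec-3-en-8-yl acetate | CC(C)(C)[Si](C)(C)O[C@H]1C/C=C(\C)CC[C@@H](C(C)C)[C@@H](OC(C)=O)[C@@H]2O[C@]12C | intermediate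
29 | (1S,3E,7S,8R,9S,10R)-8-acetoxy-9,10-epoxy-4,10-dimethyl-7-(propan-2-yl)cyclodec-3-en-1-ol | O[C@H]1C/C=C(\C)CC[C@@H](C(C)C)[C@@H](OC(C)=O)[C@@H]2O[C@]12C | intermediate
30 | angelic acid, (2Z)-2-methylbut-2-enoic acid | C/C=C(/C)C(=O)O | starting material
31 | (2Z)-2-methylbut-2-enoic 2,4,6-trichlorobenzoic anhydride (not isolated) | C/C=C(/C)C(=O)OC(=O)c1c(Cl)cc(Cl)cc1Cl | intermediate
32 | (1S,3E,7S,8R,9S,10R)-8-acetoxy-9,10-epoxy-4,10-dimethyl-7-(propan-2-yl)cyclodec-3-en-1-yl (2Z)-2-methylbut-2-enoate | C/C=C(/C)C(=O)O[C@H]1C/C=C(\C)CC[C@@H](C(C)C)[C@@H](OC(C)=O)[C@@H]2O[C@]12C | target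

**Step count and risks**

Total steps: 22. Longest linear sequence: 20 (steps 1–7, then 10–22).

Steps most likely to fail:

1. Step 17. Lithiation may take place at the C12 methylene instead of C8, a [1,2]-shift may compete, or C7 may attack the wrong face of the allyl anion if the bias from C1 is too weak. Fallback: the same C7–C8 bond and ring can be made without any deprotonation by a Lewis-acid-promoted intramolecular allylstannane–aldehyde addition. Setting out from chloro alcohol 22, Bu3SnLi (2.2 equiv, THF, −78 °C; the first equivalent is spent on the hydroxyl) would displace the chloride to give allylstannane F1. Dess–Martin periodinane (NaHCO3, CH2Cl2) would then give (Z)-enal F2. BF3·OEt2 (CH2Cl2, −78 °C, high dilution) should close the ten-membered ring by SE2′ attack of C7 on the C8 aldehyde through an open transition state, which favours the same syn C7/C8 pattern and generates the isopropenyl group. The route is rejoined at dienol 25.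

2. Step 10. The allylbarium may couple with unreacted chloride while it forms or attack through its γ-carbon, and the (Z)-enone or its β,γ-olefin may isomerise under the basic conditions. Fallback: setting out from amide 14, i-Bu2AlH (THF, −78 °C) would give (Z)-enal F3. Allylbarium 15 is known to add to aldehydes at its α-carbon and would give racemic alcohol F4. Dess–Martin oxidation (NaHCO3, CH2Cl2) returns to ketone 16, after which C1 is set in step 11 as before.

3. Step 19. In the flexible ten-membered ring the oxygen may be delivered to the wrong face of C9=C10, or the allylic alcohol may be oxidised to the enone. Fallback: let the C1 hydroxyl direct instead. Setting out from 26, acetylation (Ac2O, pyridine, DMAP) would give acetate F5 and Bu4NF/AcOH would free the C1 hydroxyl to give hydroxy acetate F6. VO(acac)2/t-BuOOH should then epoxidise C9=C10 from the face of the C1 oxygen, which by the same A(1,3) argument is the face needed, since the oxirane of the target is threo to both the C1 and the C8 oxygen. The route is rejoined at epoxy alcohol 29.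

Further compounds
F1 | step 17 | (2Z,4S,6E,10Z)-4-[(tert-butyldimethylsilyl)oxy]-3,7,11-trimethyl-12-(tributylstannyl)dodeca-2,6,10-trien-1-ol | OC/C=C(/C)[C@@H](O[Si](C)(C)C(C)(C)C)C/C=C(\C)CC/C=C(/C)C[Sn](CCCC)(CCCC)CCCC
F2 | step 17 | (2Z,4S,6E,10Z)-4-[(tert-butyldimethylsilyl)oxy]-3,7,11-trimethyl-12-(tributylstannyl)dodeca-2,6,10-trienal | O=C/C=C(/C)[C@@H](O[Si](C)(C)C(C)(C)C)C/C=C(\C)CC/C=C(/C)C[Sn](CCCC)(CCCC)CCCC
F3 | step 10 | (2Z)-4-[(tert-butyldimethylsilyl)oxy]-2-methylbut-2-enal | CC(C)(C)[Si](C)(C)OC/C=C(/C)C=O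
F4 | step 10 | racemic (2Z,6E,10Z)-1-[(tert-butyldimethylsilyl)oxy]-3,7,11-trimethyl-12-[(triethylsilyl)oxy]dodeca-2,6,10-trien-4-ol | CC(C)(C)[Si](C)(C)OC/C=C(/C)C(O)C/C=C(\C)CC/C=C(/C)CO[Si](CC)(CC)CC
F5 | step 19 | (1S,3E,7S,8R,9Z)-1-[(tert-butyldimethylsilyl)oxy]-4,10-dimethyl-7-(propan-2-yl)cyclodeca-3,9-dien-8-yl acetate | CC(C)(C)[Si](C)(C)O[C@H]1C/C=C(\C)CC[C@@H](C(C)C)[C@@H](OC(C)=O)/C=C1/C
F6 | step 19 | (1S,3E,7S,8R,9Z)-8-acetoxy-4,10-dimethyl-7-(propan-2-yl)cyclodeca-3,9-dien-1-ol | O[C@H]1C/C=C(\C)CC[C@@H](C(C)C)[C@@H](OC(C)=O)/C=C1/C
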